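**Retrosynthetic overview**
1. Target 16 ⇐ 15: the ring B C4' phenol travels as a benzyl ether and is freed in the last step.
2. 15 ⇐ 11 + 12 (key): ring A is cut at C6–C1 and C3–C2. The strategy rests on the ring A pattern: adjacent C1 (CO2Me) and C2 (Me) are methyl but-2-ynoate, and C3 (Me)–C4 (O-aroyl)–C5 (Me)–C6 (OH) is a ketene acetal diene that already carries the ring B ester on the C4 oxygen.
3. 11 ⇐ 9 ⇐ 7 + 6: the diene comes from γ-deprotonation and O-silylation of the enol ester made by O-acylating methyl 2-methyl-3-oxopentanoate, so the hindered depside C(=O)–O bond is made on an enolate oxygen before ring A exists.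
4. 6 ⇐ 1: ring B is bought as methyl 2,4-dihydroxy-3,6-dimethylbenzoate and elaborated by C5' chlorination, 4'-O-benzylation, 2'-O-methylation, saponification and acid chloride formation.
5. Ring order: ring B is purchased; ring A is the only ring formed (step 8).

Key step: step 8

Remark: the target has no stereocentre and its aryl ester bonds rotate freely, so it is achiral and no enantiocontrol is needed; alkene geometries are given where they matter.
Remark: ring A locants are C1 (CO2Me), C2 (Me), C3 (Me), C4 (O-aroyl), C5 (Me), C6 (OH); ring B locants are C1' (carbonyl carbon), C2' (OMe), C3' (Me), C4' (OH/OBn), C5' (Cl), C6' (Me). Ar'CO stands for 4-(benzyloxy)-5-chloro-2-methoxy-3,6-dimethylbenzoyl.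
Remark: salts that are only protonated or hydrolysed in the aqueous work-up (phenoxides, the potassium carboxylate of step 4, boron complexes of step 9) are not numbered.

Step 1
Reactants: 1 methyl 2,4-dihydroxy-3,6-dimethylbenzoate
Product: 2 methyl 5-chloro-2,4-dihydroxy-3,6-dimethylbenzoate
Conditions: SO2Cl2 (1.05 equiv), Et2O, 0 °C → rt
Reagents that add atoms: sulfuryl chloride, O=S(=O)(Cl)Cl
Why: Electrophilic aromatic chlorination goes to C5', the only unsubstituted ring carbon (ortho to the 4'-OH, para to the 2'-OH), and one equivalent at low temperature should avoid ipso attack.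

Step 2
Reactants: 2 methyl 5-chloro-2,4-dihydroxy-3,6-dimethylbenzoate
Product: 3 methyl 4-(benzyloxy)-5-chloro-2-hydroxy-3,6-dimethylbenzoate
Conditions: BnBr (1.05 equiv), K2CO3, acetone, reflux
Reagents that add atoms: benzyl bromide, BrCc1ccccc1
Why: Williamson etherification should be selective for the 4'-OH, which is acidified by the ortho chlorine, because the 2'-OH is hydrogen-bonded to the ester carbonyl and is less acidic and less nucleophilic.

Step 3
Reactants: 3 methyl 4-(benzyloxy)-5-chloro-2-hydroxy-3,6-dimethylbenzoate
Product: 4 methyl 4-(benzyloxy)-5-chloro-2-methoxy-3,6-dimethylbenzoate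
Conditions: MeI, K2CO3, DMF, 60 °C
Reagents that add atoms: iodomethane, CI
Why: Williamson methylation of the remaining chelated 2'-OH only needs the more forcing DMF/heat conditions, and nothing else in 3 can be alkylated.

Step 4
Reactants: 4 methyl 4-(benzyloxy)-5-chloro-2-methoxy-3,6-dimethylbenzoate
Product: 5 4-(benzyloxy)-5-chloro-2-methoxy-3,6-dimethylbenzoic acid
Conditions: KOH, DMSO–H2O (4:1), 90 °C; then aq. HCl
Reagents that add atoms: potassium hydroxide, [K+].[OH-]
Why: Saponification of the di-ortho-substituted methyl ester is slow but should proceed with poorly solvated hydroxide in hot aqueous DMSO, to which the benzyl ether, the methyl ether and the aryl chloride are inert.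

Step 5
Reactants: 5 4-(benzyloxy)-5-chloro-2-methoxy-3,6-dimethylbenzoic acid
Product: 6 4-(benzyloxy)-5-chloro-2-methoxy-3,6-dimethylbenzoyl chloride
Conditions: (COCl)2, DMF (cat.), CH2Cl2, 0 °C → rt; used crude
Reagents that add atoms: oxalyl chloride, O=C(Cl)C(=O)Cl
Why: Vilsmeier-type activation converts the acid into the acid chloride without touching the aryl ethers, and a hindered aroyl chloride of this kind is stable enough to be carried on crude.

Step 6
Reactants: 6 4-(benzyloxy)-5-chloro-2-methoxy-3,6-dimethylbenzoyl chloride; 7 methyl 2-methyl-3-oxopentanoate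
Product: 9 methyl (E)-3-(Ar'CO-oxy)-2-methylpent-2-enoate, via sodium enolate of the keto ester 8 (not isolated)
Conditions: NaH (1.1 equiv), THF–DMPU (4:1), 0 °C; then 6, 0 °C → rt
Reagents that add atoms: none
Why: O-Acylation of a β-keto ester enolate: the dissociated sodium enolate should react with the hard, hindered aroyl chloride at oxygen because C-acylation would build a quaternary carbon next to a di-ortho-substituted aroyl group, and the non-chelated enolate is expected to give mainly the E enol ester (ethyl syn to CO2Me), while any Z isomer leads to the same dienolate in step 7 since this double bond becomes the central single bond of the diene.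

Step 7
Reactants: 9 methyl (E)-3-(Ar'CO-oxy)-2-methylpent-2-enoate
Product: 11 (1Z,3Z)-1-methoxy-2-methyl-1-(trimethylsilyloxy)penta-1,3-dien-3-yl 4-(benzyloxy)-5-chloro-2-methoxy-3,6-dimethylbenzoate, via lithium dienolate 10 (not isolated)
Conditions: LDA (1.1 equiv), TMSCl (1.5 equiv, present from the start), THF, –78 → 0 °C; pentane, filtration under Ar; crude 11 used at once
Reagents that add atoms: chlorotrimethylsilane, C[Si](C)(C)Cl
Why: Vinylogous (γ) deprotonation and O-silylation of a β-oxygenated enoate, the standard way to ketene acetal dienes from 3-alkoxy enoates: the α-carbon is fully substituted, the γ-CH2 lies syn to the ester carbonyl and is far more acidic than the C6' methyl of the twisted aroate, the aroyl carbonyl is shielded by two ortho groups, TMSCl traps the dienolate on oxygen before it can expel the aroate, and allylic 1,3-strain should place the terminal methyl cis to the aroyloxy group (3Z).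

Step 8
Reactants: 11 (1Z,3Z)-1-methoxy-2-methyl-1-(trimethylsilyloxy)penta-1,3-dien-3-yl 4-(benzyloxy)-5-chloro-2-methoxy-3,6-dimethylbenzoate; 12 methyl but-2-ynoate
Product: 15 methyl 4-(Ar'CO-oxy)-6-hydroxy-2,3,5-trimethylbenzoate (ring B O-benzyl depside), via cyclohexa-1,4-diene cycloadduct 13 (not isolated), via cyclohexa-2,5-dienone 14 (not isolated)
Conditions: 12 (5 equiv, neat), sealed tube, 120 °C; then 1 M HCl, THF, rt
Reagents that add atoms: none
Why: Diene 11, whose HOMO is raised by the two ketene acetal oxygens, the acyloxy oxygen and two methyl groups, should add to the electron-poor alkyne 12 in a thermal, concerted but asynchronous normal-demand [4+2] cycloaddition that forms the C6–C1 and C3–C2 bonds; the closest known reaction type is the Diels–Alder/aromatization of 1,1,3-trioxygenated ketene acetal dienes with alkynoates, the only change being an aroyl instead of a silyl or alkyl group on the 3-oxygen, which lowers diene reactivity and is met with excess neat dienophile and heat. Ring A closes as a six-membered carbocycle by this single intermolecular suprafacial [4+2] addition, giving the cyclohexa-1,4-diene 13. Aqueous acid then hydrolyses the mixed methyl silyl ketal at C6 (methanol leaves, silicon is lost from oxygen) to the cross-conjugated dienone 14, which tautomerizes by moving the C3 hydrogen to oxygen and gives the C6 phenol hydrogen-bonded to the C1 ester. No stereocentre remains, because the C3 and C6 centres of 13 and the C3 centre of 14 are destroyed on aromatization. The step needs regioselectivity, and the diene secures it: both oxygen patterns put the largest HOMO coefficient on the CH(Me) terminus, which bonds to the β-carbon of the alkynoate, so that CO2Me ends next to OH and the C2 and C3 methyls are adjacent, while the (3Z) geometry keeps the terminal methyl outside so the s-cis conformer is accessible.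

Step 9
Reactants: 15 methyl 4-(Ar'CO-oxy)-6-hydroxy-2,3,5-trimethylbenzoate
Product: 16 methyl 4-[(5-chloro-4-hydroxy-2-methoxy-3,6-dimethylbenzoyl)oxy]-6-hydroxy-2,3,5-trimethylbenzoate (target)
Conditions: BCl3 (3 equiv), C6HMe5 (5 equiv), CH2Cl2, –78 °C; then H2O
Reagents that add atoms: none
Why: Lewis acid cleavage of an aryl benzyl ether: BCl3 coordinates the twisted, basic C4' ether oxygen and the benzyl cation is taken up by pentamethylbenzene (Friedel–Crafts scavenger), which at –78 °C should spare the C2' methyl ether, both esters and the C–Cl bond that hydrogenolysis would endanger.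

**Compound list**
1 | methyl 2,4-dihydroxy-3,6-dimethylbenzoate | COC(=O)c1c(C)cc(O)c(C)c1O | starting material
2 | methyl 5-chloro-2,4-dihydroxy-3,6-dimethylbenzoate | COC(=O)c1c(C)c(Cl)c(O)c(C)c1O | intermediate
3 | methyl 4-(benzyloxy)-5-chloro-2-hydroxy-3,6-dimethylbenzoate | COC(=O)c1c(C)c(Cl)c(OCc2ccccc2)c(C)c1O | intermediate
4 | methyl 4-(benzyloxy)-5-chloro-2-methoxy-3,6-dimethylbenzoate | COC(=O)c1c(C)c(Cl)c(OCc2ccccc2)c(C)c1OC | intermediate
5 | 4-(benzyloxy)-5-chloro-2-methoxy-3,6-dimethylbenzoic acid | OC(=O)c1c(C)c(Cl)c(OCc2ccccc2)c(C)c1OC | intermediate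
6 | 4-(benzyloxy)-5-chloro-2-methoxy-3,6-dimethylbenzoyl chloride | O=C(Cl)c1c(C)c(Cl)c(OCc2ccccc2)c(C)c1OC | intermediate
7 | methyl 2-methyl-3-oxopentanoate (racemic, centre lost in step 6) | CCC(=O)C(C)C(=O)OC | starting material
8 | sodium enolate of methyl 2-methyl-3-oxopentanoate (delocalized, not isolated) | CCC([O-])=C(C)C(=O)OC.[Na+] | intermediate
9 | methyl (E)-3-{[4-(benzyloxy)-5-chloro-2-methoxy-3,6-dimethylbenzoyl]oxy}-2-methylpent-2-enoate | CC/C(OC(=O)c1c(C)c(Cl)c(OCc2ccccc2)c(C)c1OC)=C(/C)C(=O)OC | intermediate
10 | lithium (1Z,3Z)-dienolate of 9 (not isolated) | C/C=C(OC(=O)c1c(C)c(Cl)c(OCc2ccccc2)c(C)c1OC)/C(C)=C(/OC)[O-].[Li+] | intermediate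
11 | (1Z,3Z)-1-methoxy-2-methyl-1-(trimethylsilyloxy)penta-1,3-dien-3-yl 4-(benzyloxy)-5-chloro-2-methoxy-3,6-dimethylbenzoate | C/C=C(OC(=O)c1c(C)c(Cl)c(OCc2ccccc2)c(C)c1OC)/C(C)=C(/OC)O[Si](C)(C)C | intermediate
12 | methyl but-2-ynoate | CC#CC(=O)OC | starting material
13 | methyl 4-{[4-(benzyloxy)-5-chloro-2-methoxy-3,6-dimethylbenzoyl]oxy}-6-methoxy-2,3,5-trimethyl-6-(trimethylsilyloxy)cyclohexa-1,4-diene-1-carboxylate (racemic diastereomer mixture, not isolated) | COC(=O)C1=C(C)C(C)C(OC(=O)c2c(C)c(Cl)c(OCc3ccccc3)c(C)c2OC)=C(C)C1(OC)O[Si](C)(C)C | intermediate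
14 | methyl 4-{[4-(benzyloxy)-5-chloro-2-methoxy-3,6-dimethylbenzoyl]oxy}-2,3,5-trimethyl-6-oxocyclohexa-1,4-diene-1-carboxylate (racemic, not isolated) | COC(=O)C1=C(C)C(C)C(OC(=O)c2c(C)c(Cl)c(OCc3ccccc3)c(C)c2OC)=C(C)C1=O | intermediate
15 | methyl 4-{[4-(benzyloxy)-5-chloro-2-methoxy-3,6-dimethylbenzoyl]oxy}-6-hydroxy-2,3,5-trimethylbenzoate | COC(=O)c1c(C)c(C)c(OC(=O)c2c(C)c(Cl)c(OCc3ccccc3)c(C)c2OC)c(C)c1O | intermediate
16 | methyl 4-[(5-chloro-4-hydroxy-2-methoxy-3,6-dimethylbenzoyl)oxy]-6-hydroxy-2,3,5-trimethylbenzoate | COC(=O)c1c(C)c(C)c(OC(=O)c2c(C)c(Cl)c(O)c(C)c2OC)c(C)c1O | target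

Total step count: 9. Longest linear sequence: 9 steps (1 → 16).

**Steps most likely to fail**

Step 8. The cycloaddition of a tetrasubstituted acyloxy diene with a β-substituted alkynoate may be so slow that thermal decay of the silyl ketene acetal (silyl migration, loss of the aroyloxy group) outruns ring formation. The fallback sets out from 11 and replaces the alkyne by its more reactive allene isomer, methyl buta-2,3-dienoate (C=C=CC(=O)OC), a known alkynoate surrogate in Diels–Alder/aromatization sequences with oxygenated dienes. Cycloaddition across its α,β-double bond in toluene at 60–80 °C should give the 2-methylidene cyclohexene cycloadduct F1 with the same regiochemistry, since the central allene carbon is the β-carbon. Treatment with aqueous HCl in THF, followed by catalytic TsOH if needed, hydrolyses the ketal, enolizes the resulting β-keto ester and moves the exocyclic double bond into the ring, and the route is rejoined at 15.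

Step 7. The amide base may deprotonate the C6' methyl of ring B (lateral metalation of an ortho-toluate), or the dienolate may expel the aroate or transfer the acyl group before it is silylated. The fallback keeps the same ring A disconnection but takes ring B out of the base step. It sets out from 7, which is converted with TMSCl/Et3N into the silyl enol ether methyl 2-methyl-3-(trimethylsilyloxy)pent-2-enoate F2 and then with LDA/TMSCl at –78 °C into the bis-silyloxy diene (1Z,3Z)-1-methoxy-2-methyl-1,3-bis(trimethylsilyloxy)penta-1,3-diene F3. This more electron-rich diene is heated with 12 (110–130 °C) to the bis-silyl cyclohexa-1,4-diene cycloadduct F4, which is not isolated; acid work-up should give methyl 4,6-dihydroxy-2,3,5-trimethylbenzoate F5. Its free C4 hydroxyl (the C6 hydroxyl is chelated to the ester) is acylated selectively with acid chloride 6 (NaH, 1 equiv, THF, 0 °C → rt), and the route is rejoined at 15. The cost is an esterification between two di-ortho-substituted partners, which is why this is not the first choice.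

Step 9. The Lewis acid may over-react by demethylating the C2' methyl ether ortho to the depside carbonyl, or the hindered benzyl ether may cleave only at temperatures where this competes. The fallback sets out from 15 and removes the benzyl group reductively instead: H2 (1 atm), 10% Pd/C, EtOAc, rt, stopped after one equivalent of hydrogen, which returns to the route at 16 without any new compound (F0). Its own hazard, hydrodechlorination, is limited by neutral, base-free conditions.

**Further compounds**
F1 | step 8 | methyl 4-{[4-(benzyloxy)-5-chloro-2-methoxy-3,6-dimethylbenzoyl]oxy}-6-methoxy-3,5-dimethyl-2-methylidene-6-(trimethylsilyloxy)cyclohex-4-ene-1-carboxylate (diastereomer mixture) | COC(=O)C1C(=C)C(C)C(OC(=O)c2c(C)c(Cl)c(OCc3ccccc3)c(C)c2OC)=C(C)C1(OC)O[Si](C)(C)C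
F2 | step 7 | methyl 2-methyl-3-(trimethylsilyloxy)pent-2-enoate (E/Z mixture) | CCC(O[Si](C)(C)C)=C(C)C(=O)OC
F3 | step 7 | (1Z,3Z)-1-methoxy-2-methyl-1,3-bis(trimethylsilyloxy)penta-1,3-diene | C/C=C(O[Si](C)(C)C)/C(C)=C(/OC)O[Si](C)(C)C
F4 | step 7 | methyl 6-methoxy-2,3,5-trimethyl-4,6-bis(trimethylsilyloxy)cyclohexa-1,4-diene-1-carboxylate (diastereomer mixture) | COC(=O)C1=C(C)C(C)C(O[Si](C)(C)C)=C(C)C1(OC)O[Si](C)(C)C
F5 | step 7 | methyl 4,6-dihydroxy-2,3,5-trimethylbenzoate | COC(=O)c1c(C)c(C)c(O)c(C)c1O
F0 | step 9 | none | none
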